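**Retrosynthetic overview**
1. The target is released last by hydrogenolysis of a 7,3',5'-tri-O-benzyl flavone; the methyl ethers are already in place.
2. Ring C (the pyranone) is the only ring built, by I2/DMSO oxidative cyclisation of a 2'-hydroxychalcone.
3. The chalcone Cα–Cβ bond comes from an intermolecular Claisen–Schmidt aldol condensation of a ring A acetophenone with a ring B benzaldehyde.
4. The ring A acetophenone comes from 2,5-dimethoxyresorcinol (Hoesch acylation, then selective 4-O-benzylation), itself made from the ring B aldehyde by Baeyer–Villiger oxidation, O-methylation and debenzylation.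
5. The ring B aldehyde, 3,5-bis(benzyloxy)-4-methoxybenzaldehyde, comes from methyl gallate, so both aromatic rings derive from one cheap starting material.

Assumption: the target, 7-hydroxy-2-(3,5-dihydroxy-4-methoxyphenyl)-5,8-dimethoxy-4H-chromen-4-one, has no stereocentre, so it is made as the achiral compound drawn and no stereocontrol is needed.

The aldehyde made in step 4 is divided: one part is carried through steps 5–9 to ring A, the other is the ring B partner in step 10.

**Route**

Step 1
Reactants: 1 methyl gallate (methyl 3,4,5-trihydroxybenzoate)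
Product: 2 methyl 3,5-dihydroxy-4-methoxybenzoate
Conditions: MeI (1.0 equiv), K2CO3 (1.0 equiv), DMF, 0 °C to rt, 24 h
Reagents that add atoms: iodomethane, CI
Why: The 4-OH, para to the ester, is the most acidic phenol of a gallate, so one equivalent of base and MeI gives selective Williamson O-methylation there.

Step 2
Reactants: 2 methyl 3,5-dihydroxy-4-methoxybenzoate
Product: 3 methyl 3,5-bis(benzyloxy)-4-methoxybenzoate
Conditions: BnBr (2.4 equiv), K2CO3 (3 equiv), DMF, 60 °C
Reagents that add atoms: benzyl bromide, BrCc1ccccc1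
Why: Williamson etherification of the two remaining phenols goes to completion with excess benzyl bromide, and the ester is stable to carbonate.

Step 3
Reactants: 3 methyl 3,5-bis(benzyloxy)-4-methoxybenzoate
Product: 4 [3,5-bis(benzyloxy)-4-methoxyphenyl]methanol
Conditions: LiAlH4, THF, 0 °C to rt; H2O/15% NaOH work-up
Reagents that add atoms: none
Why: Hydride reduction of the ester with LiAlH4 gives the benzylic alcohol cleanly, and aryl benzyl and methyl ethers are inert.

Step 4
Reactants: 4 [3,5-bis(benzyloxy)-4-methoxyphenyl]methanol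
Product: 5 3,5-bis(benzyloxy)-4-methoxybenzaldehyde
Conditions: activated MnO2 (10 equiv), CH2Cl2, rt
Reagents that add atoms: none
Why: MnO2 oxidation is selective for benzylic alcohols and stops at the aldehyde without over-oxidation.

Step 5
Reactants: 5 3,5-bis(benzyloxy)-4-methoxybenzaldehyde
Product: 7 3,5-bis(benzyloxy)-4-methoxyphenol, via aryl formate 6 (not isolated)
Conditions: mCPBA (1.5 equiv), CH2Cl2, 0 °C to rt; then K2CO3 (cat.), MeOH, rt; dilute HCl work-up
Reagents that add atoms: 3-chloroperoxybenzoic acid (mCPBA), O=C(OO)c1cccc(Cl)c1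
Why: In this Baeyer–Villiger (Dakin-type) oxidation the electron-rich trialkoxyaryl group migrates in preference to hydrogen to give the aryl formate, which mild methanolysis converts to the phenol.

Step 6
Reactants: 7 3,5-bis(benzyloxy)-4-methoxyphenol
Product: 8 1,3-bis(benzyloxy)-2,5-dimethoxybenzene
Conditions: MeI (1.5 equiv), K2CO3 (2 equiv), acetone, reflux
Reagents that add atoms: iodomethane, CI
Why: Williamson O-methylation of the only free phenol fixes the future 5-OMe of the flavone.

Step 7
Reactants: 8 1,3-bis(benzyloxy)-2,5-dimethoxybenzene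
Product: 9 2,5-dimethoxybenzene-1,3-diol (2,5-dimethoxyresorcinol)
Conditions: H2 (1 atm), 10% Pd/C, EtOAc/MeOH, rt; used directly under N2
Reagents that add atoms: none
Why: Catalytic hydrogenolysis removes both benzyl ethers and leaves the methyl ethers, giving a symmetric resorcinol whose two free ring positions are equivalent.

Step 8
Reactants: 9 2,5-dimethoxybenzene-1,3-diol
Product: 11 1-(2,4-dihydroxy-3,6-dimethoxyphenyl)ethan-1-one, via ketimine hydrochloride 10 (not isolated)
Conditions: MeCN (3 equiv), ZnCl2 (0.5 equiv), dry HCl gas, Et2O, 0 °C, 24 h; then H2O, reflux, 1 h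
Reagents that add atoms: acetonitrile, CC#N; water, O
Why: In this Hoesch acylation the nitrilium electrophile attacks the phloroglucinol-type ring at the only kind of free position, and the resulting ketimine salt hydrolyses to the mono-acetyl ketone.

Step 9
Reactants: 11 1-(2,4-dihydroxy-3,6-dimethoxyphenyl)ethan-1-one
Product: 12 1-[4-(benzyloxy)-2-hydroxy-3,6-dimethoxyphenyl]ethan-1-one
Conditions: BnBr (1.05 equiv), K2CO3 (1.1 equiv), acetone, reflux
Reagents that add atoms: benzyl bromide, BrCc1ccccc1
Why: The 2-OH is hydrogen-bonded to the ketone and poorly nucleophilic, so one equivalent of benzyl bromide gives selective Williamson benzylation of the more acidic 4-OH.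

Step 10
Reactants: 12 1-[4-(benzyloxy)-2-hydroxy-3,6-dimethoxyphenyl]ethan-1-one; 5 3,5-bis(benzyloxy)-4-methoxybenzaldehyde
Product: 14 (E)-1-[4-(benzyloxy)-2-hydroxy-3,6-dimethoxyphenyl]-3-[3,5-bis(benzyloxy)-4-methoxyphenyl]prop-2-en-1-one, via aldol adduct 13 (not isolated)
Conditions: 50% aq. KOH (excess), EtOH/THF, rt, 48–72 h; then cold dilute HCl
Reagents that add atoms: none
Why: In this Claisen–Schmidt aldol condensation the methyl ketone enolate adds to the non-enolisable aldehyde and E1cB dehydration gives the conjugated chalcone as the thermodynamic E alkene, erasing the aldol stereocentre.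

Step 11
Reactants: 14 (E)-1-[4-(benzyloxy)-2-hydroxy-3,6-dimethoxyphenyl]-3-[3,5-bis(benzyloxy)-4-methoxyphenyl]prop-2-en-1-one
Product: 16 7-(benzyloxy)-2-[3,5-bis(benzyloxy)-4-methoxyphenyl]-5,8-dimethoxy-4H-chromen-4-one, via flavanone 15 (not isolated)
Conditions: I2 (0.1 equiv), DMSO, 120 °C, 2–4 h; aq. Na2S2O3 work-up
Reagents that add atoms: none
Why: In this I2/DMSO oxidative cyclisation, intramolecular oxa-Michael addition closes ring C to the racemic flavanone, α-iodination and loss of HI introduce the C2=C3 bond (removing the stereocentre), and DMSO re-oxidises HI to I2.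

Step 12
Reactants: 16 7-(benzyloxy)-2-[3,5-bis(benzyloxy)-4-methoxyphenyl]-5,8-dimethoxy-4H-chromen-4-one
Product: 17 7-hydroxy-2-(3,5-dihydroxy-4-methoxyphenyl)-5,8-dimethoxy-4H-chromen-4-one
Conditions: H2 (1 atm), 10% Pd/C, THF/MeOH (1:1), rt
Reagents that add atoms: none
Why: Hydrogenolysis cleaves the three benzyl ethers at room temperature and 1 atm without reducing the chromone C2=C3 bond or touching the three methyl ethers, giving the achiral target.

**Compound list**
1 | methyl gallate (methyl 3,4,5-trihydroxybenzoate) | COC(=O)c1cc(O)c(O)c(O)c1 | starting material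
2 | methyl 3,5-dihydroxy-4-methoxybenzoate | COC(=O)c1cc(O)c(OC)c(O)c1 | intermediate
3 | methyl 3,5-bis(benzyloxy)-4-methoxybenzoate | COC(=O)c1cc(OCc2ccccc2)c(OC)c(OCc2ccccc2)c1 | intermediate
4 | [3,5-bis(benzyloxy)-4-methoxyphenyl]methanol | OCc1cc(OCc2ccccc2)c(OC)c(OCc2ccccc2)c1 | intermediate
5 | 3,5-bis(benzyloxy)-4-methoxybenzaldehyde | O=Cc1cc(OCc2ccccc2)c(OC)c(OCc2ccccc2)c1 | intermediate
6 | 3,5-bis(benzyloxy)-4-methoxyphenyl formate (not isolated) | O=COc1cc(OCc2ccccc2)c(OC)c(OCc2ccccc2)c1 | intermediate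
7 | 3,5-bis(benzyloxy)-4-methoxyphenol | Oc1cc(OCc2ccccc2)c(OC)c(OCc2ccccc2)c1 | intermediate
8 | 1,3-bis(benzyloxy)-2,5-dimethoxybenzene | COc1cc(OCc2ccccc2)c(OC)c(OCc2ccccc2)c1 | intermediate
9 | 2,5-dimethoxybenzene-1,3-diol | COc1cc(O)c(OC)c(O)c1 | intermediate
10 | 1-(2,4-dihydroxy-3,6-dimethoxyphenyl)ethan-1-imine, present as its hydrochloride (not isolated; drawn as the free ketimine) | CC(=N)c1c(O)c(OC)c(O)cc1OC | intermediate
11 | 1-(2,4-dihydroxy-3,6-dimethoxyphenyl)ethan-1-one | CC(=O)c1c(O)c(OC)c(O)cc1OC | intermediate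
12 | 1-[4-(benzyloxy)-2-hydroxy-3,6-dimethoxyphenyl]ethan-1-one | CC(=O)c1c(O)c(OC)c(OCc2ccccc2)cc1OC | intermediate
13 | 1-[4-(benzyloxy)-2-hydroxy-3,6-dimethoxyphenyl]-3-[3,5-bis(benzyloxy)-4-methoxyphenyl]-3-hydroxypropan-1-one, racemic (not isolated) | O=C(CC(O)c1cc(OCc2ccccc2)c(OC)c(OCc2ccccc2)c1)c1c(O)c(OC)c(OCc2ccccc2)cc1OC | intermediate
14 | (E)-1-[4-(benzyloxy)-2-hydroxy-3,6-dimethoxyphenyl]-3-[3,5-bis(benzyloxy)-4-methoxyphenyl]prop-2-en-1-one | O=C(/C=C/c1cc(OCc2ccccc2)c(OC)c(OCc2ccccc2)c1)c1c(O)c(OC)c(OCc2ccccc2)cc1OC | intermediate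
15 | 7-(benzyloxy)-2-[3,5-bis(benzyloxy)-4-methoxyphenyl]-5,8-dimethoxy-2,3-dihydro-4H-chromen-4-one, racemic (not isolated) | COc1cc(OCc2ccccc2)c(OC)c2OC(c3cc(OCc4ccccc4)c(OC)c(OCc4ccccc4)c3)CC(=O)c12 | intermediate
16 | 7-(benzyloxy)-2-[3,5-bis(benzyloxy)-4-methoxyphenyl]-5,8-dimethoxy-4H-chromen-4-one | COc1cc(OCc2ccccc2)c(OC)c2oc(-c3cc(OCc4ccccc4)c(OC)c(OCc4ccccc4)c3)cc(=O)c12 | intermediate
17 | 7-hydroxy-2-(3,5-dihydroxy-4-methoxyphenyl)-5,8-dimethoxy-4H-chromen-4-one | COc1c(O)cc(-c2cc(=O)c3c(OC)cc(O)c(OC)c3o2)cc1O | target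

**Totals**
Total step count: 12.
Longest linear sequence: 12 steps (1 to 17 through the ring A branch). The ring B partner needs only steps 1–4 and re-enters at step 10.

**Three steps most likely to fail, with fallbacks**

Step 1 (selective 4-O-methylation; over-methylation or 3-O-methylation would lower the yield). The fallback sets out from compound 1. Peracetylation (Ac2O, pyridine, rt) gives methyl 3,4,5-triacetoxybenzoate F1. Heating F1 with MeI and K2CO3 in acetone cleaves only the most labile acetate, the one para to the ester, giving methyl 3,5-diacetoxy-4-hydroxybenzoate F2 as its potassium phenoxide in the flask. This is methylated in place to methyl 3,5-diacetoxy-4-methoxybenzoate F3. Methanolysis of the two remaining acetates (K2CO3 cat., MeOH, rt) comes back to the route at compound 2. The regiochemistry is then set by acetate lability rather than by competitive phenol alkylation.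

Step 5 (Baeyer–Villiger; hydrogen migration to the benzoic acid could compete because the 4-OMe is twisted out of conjugation). The fallback sets out from compound 3. Addition of MeMgBr (3 equiv, THF, 0 °C to rt) gives 2-[3,5-bis(benzyloxy)-4-methoxyphenyl]propan-2-ol F4. Treatment with 50% H2O2 and BF3·OEt2 in CH2Cl2 at 0 °C forms 2-[3,5-bis(benzyloxy)-4-methoxyphenyl]propan-2-yl hydroperoxide F5 in the flask. F5 undergoes acid-catalysed aryl migration (Hock-type rearrangement) with loss of acetone and comes back to the route at compound 7. No aldehyde oxidation is involved.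

Step 11 (I2/DMSO; the HI formed at 120 °C could cleave the 5-OMe or a benzyl ether, or the reaction could stall at the flavanone). The fallback sets out from compounds 12 and 3 and also bypasses step 10. A crossed Claisen condensation of the ketone enolate of 12 with ester 3 (LiN(SiMe3)2, 4 equiv, THF, −20 °C to reflux) gives 1-[4-(benzyloxy)-2-hydroxy-3,6-dimethoxyphenyl]-3-[3,5-bis(benzyloxy)-4-methoxyphenyl]propane-1,3-dione F6. Acid-catalysed cyclodehydration (p-TsOH·H2O cat., toluene, 90 °C) closes ring C and comes back to the route at compound 16. The C2=C3 bond is then already at the right oxidation level and no oxidant is needed.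

**Further compounds**
F1 | step 1 | methyl 3,4,5-triacetoxybenzoate | COC(=O)c1cc(OC(C)=O)c(OC(C)=O)c(OC(C)=O)c1
F2 | step 1 | methyl 3,5-diacetoxy-4-hydroxybenzoate (formed in the flask) | COC(=O)c1cc(OC(C)=O)c(O)c(OC(C)=O)c1
F3 | step 1 | methyl 3,5-diacetoxy-4-methoxybenzoate | COC(=O)c1cc(OC(C)=O)c(OC)c(OC(C)=O)c1
F4 | step 5 | 2-[3,5-bis(benzyloxy)-4-methoxyphenyl]propan-2-ol | CC(C)(O)c1cc(OCc2ccccc2)c(OC)c(OCc2ccccc2)c1
F5 | step 5 | 2-[3,5-bis(benzyloxy)-4-methoxyphenyl]propan-2-yl hydroperoxide (formed in the flask) | CC(C)(OO)c1cc(OCc2ccccc2)c(OC)c(OCc2ccccc2)c1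
F6 | step 11 | 1-[4-(benzyloxy)-2-hydroxy-3,6-dimethoxyphenyl]-3-[3,5-bis(benzyloxy)-4-methoxyphenyl]propane-1,3-dione | O=C(CC(=O)c1cc(OCc2ccccc2)c(OC)c(OCc2ccccc2)c1)c1c(O)c(OC)c(OCc2ccccc2)cc1OC
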